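The symmetric diarylmethane is divided at one aryl–CH2 bond into an aryllithium and an aldehyde, both drawn from a single β-resorcylate whose carboxyl carbon sits on C2 of ring A. That resorcylate is unfolded to a linear masked tetraketide, diketo-dioxinone 10. In the key step an intramolecular aldol between the dioxinone α-carbon and the far ketone forges the C1–C2 bond of ring A and aromatizes it at once. The step exploits the substitution of ring A: arylethyl chain on C1, bridge carbon on C2, O3 and O5 meta to each other; O3 emerges inside the acetonide and O5 as a free phenol, ready for separate methylation and benzylation.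

Key step: step 5

Remark on the chemistry: ring A is numbered C1 (arylethyl chain), C2 (bridge carbon), C3 (OMe), C5 (OH). Polycarbonyl compounds are drawn as keto tautomers although they should be largely enolized. The target is achiral, so no stereocentre has to be set. Ester 15 is divided into two equal portions for steps 8 and 10. The guaiacyl benzyl ether is kept in 10 because it should survive every base used and falls in the final hydrogenolysis.

Step 1
Reactants: 1 3-(4-hydroxy-3-methoxyphenyl)propanoic acid (dihydroferulic acid)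
Product: 2 3-(4-benzyloxy-3-methoxyphenyl)propanoic acid
Conditions: BnBr (1.3 equiv), NaOH (3 equiv), EtOH–H2O, reflux; then aq. HCl to pH 2
Reagents that add atoms: benzyl bromide, BrCc1ccccc1
Why: Williamson etherification, in which the phenoxide of the dianion is far more nucleophilic than the carboxylate in the protic medium and any benzyl ester that forms is saponified by the excess hydroxide before acidification.

Step 2
Reactants: 2 3-(4-benzyloxy-3-methoxyphenyl)propanoic acid
Product: 4 3-(4-benzyloxy-3-methoxyphenyl)-N-methoxy-N-methylpropanamide, via acyl imidazole 3 (not isolated)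
Conditions: 1,1'-carbonyldiimidazole (1.1 equiv), CH2Cl2, rt; then MeNH(OMe)·HCl (1.3 equiv), rt
Reagents that add atoms: N,O-dimethylhydroxylamine hydrochloride, CNOC.Cl
Why: Amide coupling through acyl imidazole 3, which should transfer its acyl group cleanly to the hydroxylamine while the imidazole set free takes up the HCl.

Step 3
Reactants: 5 2,2,6-trimethyl-4H-1,3-dioxin-4-one; 6 acetyl chloride
Product: 8 2,2-dimethyl-6-(2-oxopropyl)-4H-1,3-dioxin-4-one, via lithium dienolate 7 (not isolated)
Conditions: 5 (2 equiv), LiN(SiMe3)2 (2 equiv), THF, −78 °C; then 6 (1 equiv), −78 °C; 1 M HCl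
Reagents that add atoms: none
Why: Claisen-type γ-C-acylation of the vinylogous ester dienolate 7, which reacts at its exocyclic carbon, the second equivalent of 7 serving as the base that the more acidic product consumes.

Step 4
Reactants: 8 2,2-dimethyl-6-(2-oxopropyl)-4H-1,3-dioxin-4-one; 4 3-(4-benzyloxy-3-methoxyphenyl)-N-methoxy-N-methylpropanamide
Product: 10 6-[6-(4-benzyloxy-3-methoxyphenyl)-2,4-dioxohexyl]-2,2-dimethyl-4H-1,3-dioxin-4-one, via dilithium dienediolate 9 (not isolated)
Conditions: 8 (2 equiv), LiN(iPr)2 (4 equiv), THF, −78 °C; then 4 (1 equiv), −78 to −40 °C; 1 M HCl, 0 °C; used after brief filtration through silica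
Reagents that add atoms: none
Why: Crossed Claisen condensation in the manner of the Weinreb ketone synthesis, in which dianion 9 attacks through its terminal carbon, the chelated tetrahedral adduct of the N-methoxy-N-methylamide resists a second addition, and the excess dianion takes up the acidic proton of the new β-diketone.

Step 5
Reactants: 10 6-[6-(4-benzyloxy-3-methoxyphenyl)-2,4-dioxohexyl]-2,2-dimethyl-4H-1,3-dioxin-4-one
Product: 12 5-[2-(4-benzyloxy-3-methoxyphenyl)ethyl]-7-hydroxy-2,2-dimethyl-4H-1,3-benzodioxin-4-one, via cyclic aldol 11 (not isolated)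
Conditions: Et3N (3 equiv), CH2Cl2, rt
Reagents that add atoms: none
Why: Et3N removes a proton from the doubly activated CH2 between the dioxinone and the near ketone, and the resulting vinylogous dienolate attacks the far ketone through the dioxinone α-carbon (polyketide C2 onto C7) to give aldol 11, which loses water by an E1cB path and enolizes at the remaining ring ketone to the phenol. The closest known reaction type is the base-mediated biomimetic aldol aromatization of diketo-dioxinones to acetonide-protected β-resorcylates. Ring A closes in the 6-(enolexo)-exo-trig mode by forming its C1–C2 bond. No stereocentre is created in the product, the carbinol centre of 11 being erased on dehydration. The step needs selectivity among the possible cyclization modes of the polycarbonyl chain, and the dioxinone secures it: with the carboxyl tied up as a cyclic enol ester acetal neither Claisen closure to a phloroglucinol nor lactonization to a pyrone can take place, so the C2-to-C7 aldol is the only six-membered closure left. The same mask returns O3 inside the acetonide and O5 as the free phenol, the differentiation the later steps rely on.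

Step 6
Reactants: 12 5-[2-(4-benzyloxy-3-methoxyphenyl)ethyl]-7-hydroxy-2,2-dimethyl-4H-1,3-benzodioxin-4-one
Product: 13 7-benzyloxy-5-[2-(4-benzyloxy-3-methoxyphenyl)ethyl]-2,2-dimethyl-4H-1,3-benzodioxin-4-one
Conditions: BnBr (1.2 equiv), K2CO3 (2 equiv), DMF, rt
Reagents that add atoms: benzyl bromide, BrCc1ccccc1
Why: Williamson etherification of the only free phenol (O5 of ring A), the acetonide-masked salicylate being inert to K2CO3 in DMF.

Step 7
Reactants: 13 7-benzyloxy-5-[2-(4-benzyloxy-3-methoxyphenyl)ethyl]-2,2-dimethyl-4H-1,3-benzodioxin-4-one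
Product: 15 methyl 4-benzyloxy-2-[2-(4-benzyloxy-3-methoxyphenyl)ethyl]-6-methoxybenzoate, via methyl salicylate 14 (not isolated)
Conditions: NaOMe (2 equiv), MeOH–THF, 50 °C; evaporate; then MeI (5 equiv), DMF, rt
Reagents that add atoms: sodium methoxide, [Na+].[O-]C; iodomethane, CI
Why: Acyl substitution by methoxide opens the salicylate acetonide with loss of acetone, and the sodium phenoxide so released (O3) should be methylated in DMF by a Williamson SN2 reaction.

Step 8
Reactants: 15 methyl 4-benzyloxy-2-[2-(4-benzyloxy-3-methoxyphenyl)ethyl]-6-methoxybenzoate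
Product: 16 {4-benzyloxy-2-[2-(4-benzyloxy-3-methoxyphenyl)ethyl]-6-methoxyphenyl}methanol
Conditions: LiAlH4 (1.5 equiv), THF, 0 °C to reflux; H2O, aq. NaOH work-up
Reagents that add atoms: none
Why: Ester reduction by hydride transfer from LiAlH4, which is small enough to reach the di-ortho-substituted carbonyl while the aryl benzyl and methyl ethers are inert.

Step 9
Reactants: 16 {4-benzyloxy-2-[2-(4-benzyloxy-3-methoxyphenyl)ethyl]-6-methoxyphenyl}methanol
Product: 17 4-benzyloxy-2-[2-(4-benzyloxy-3-methoxyphenyl)ethyl]-6-methoxybenzaldehyde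
Conditions: activated MnO2 (15 equiv), CH2Cl2, rt
Reagents that add atoms: none
Why: Chemoselective oxidation of an electron-rich benzylic alcohol on activated MnO2 under neutral conditions, which should stop at the aldehyde and avoids acid that would ionize the carbinol.

Step 10
Reactants: 15 methyl 4-benzyloxy-2-[2-(4-benzyloxy-3-methoxyphenyl)ethyl]-6-methoxybenzoate
Product: 18 4-benzyloxy-2-[2-(4-benzyloxy-3-methoxyphenyl)ethyl]-6-methoxybenzoic acid
Conditions: KOH (10 equiv), DMSO–H2O, 90 °C; then cold 1 M HCl to pH 3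
Reagents that add atoms: potassium hydroxide, [K+].[OH-]
Why: Saponification of the hindered ester by poorly solvated hydroxide in hot aqueous DMSO, with acidification in the cold to keep the electron-rich acid from protodecarboxylation.

Step 11
Reactants: 18 4-benzyloxy-2-[2-(4-benzyloxy-3-methoxyphenyl)ethyl]-6-methoxybenzoic acid
Product: 19 5-benzyloxy-1-[2-(4-benzyloxy-3-methoxyphenyl)ethyl]-2-iodo-3-methoxybenzene
Conditions: I2 (3 equiv), K3PO4 (1 equiv), MeCN, 100 °C, sealed tube
Reagents that add atoms: iodine, II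
Why: Transition-metal-free decarboxylative ipso-iodination of an electron-rich ortho-alkoxybenzoate, in which the carboxylate delivers iodine to its own carbon (activated by the ortho-methoxy and para-benzyloxy groups) as CO2 departs, while unactivated I2 is too weak an electrophile to substitute the other ring positions.

Step 12
Reactants: 19 5-benzyloxy-1-[2-(4-benzyloxy-3-methoxyphenyl)ethyl]-2-iodo-3-methoxybenzene; 17 4-benzyloxy-2-[2-(4-benzyloxy-3-methoxyphenyl)ethyl]-6-methoxybenzaldehyde
Product: 21 bis{4-benzyloxy-2-[2-(4-benzyloxy-3-methoxyphenyl)ethyl]-6-methoxyphenyl}methanol, via aryllithium 20 (not isolated)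
Conditions: 19 (1.2 equiv), nBuLi (1.2 equiv), THF, −78 °C; then 17 (1 equiv), −78 to 0 °C; H2O
Reagents that add atoms: none
Why: Iodine–lithium exchange, faster at −78 °C than any deprotonation or attack on the benzyl ethers, followed by 1,2-addition of the methoxy-stabilized aryllithium to the non-enolizable aldehyde; the carbinol carbon carries two identical aryl groups and is no stereocentre.

Step 13
Reactants: 21 bis{4-benzyloxy-2-[2-(4-benzyloxy-3-methoxyphenyl)ethyl]-6-methoxyphenyl}methanol
Product: 22 bis{4-hydroxy-2-[2-(4-hydroxy-3-methoxyphenyl)ethyl]-6-methoxyphenyl}methane (CNP0079383.0)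
Conditions: H2 (1 atm), Pd/C (10 wt %), EtOAc–AcOH 10:1, rt
Reagents that add atoms: none
Why: Catalytic hydrogenolysis should cleave the four benzyl ethers and the doubly benzylic C–OH bond, the latter activated by ionization to a diarylmethyl cation or para-quinone methide stabilized by the ortho and para oxygens, while methyl ethers and arenes remain untouched.

Compound list
1 | 3-(4-hydroxy-3-methoxyphenyl)propanoic acid (dihydroferulic acid) | COc1cc(CCC(=O)O)ccc1O | starting material
2 | 3-(4-benzyloxy-3-methoxyphenyl)propanoic acid | COc1cc(CCC(=O)O)ccc1OCc1ccccc1 | intermediate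
3 | 1-[3-(4-benzyloxy-3-methoxyphenyl)propanoyl]imidazole (in situ) | COc1cc(CCC(=O)n2ccnc2)ccc1OCc1ccccc1 | intermediate
4 | 3-(4-benzyloxy-3-methoxyphenyl)-N-methoxy-N-methylpropanamide | COc1cc(CCC(=O)N(C)OC)ccc1OCc1ccccc1 | intermediate
5 | 2,2,6-trimethyl-4H-1,3-dioxin-4-one | CC1=CC(=O)OC(C)(C)O1 | starting material
6 | acetyl chloride | CC(=O)Cl | starting material
7 | lithium 2,2-dimethyl-6-methylidene-6H-1,3-dioxin-4-olate, the dienolate of 5 (in situ) | [Li]OC1=CC(=C)OC(C)(C)O1 | intermediate
8 | 2,2-dimethyl-6-(2-oxopropyl)-4H-1,3-dioxin-4-one | CC(=O)CC1=CC(=O)OC(C)(C)O1 | intermediate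
9 | dilithium dienediolate of 8, deprotonated at C1 and C3 of the oxopropyl chain (in situ) | [Li]OC(=C)C=C1C=C(O[Li])OC(C)(C)O1 | intermediate
10 | 6-[6-(4-benzyloxy-3-methoxyphenyl)-2,4-dioxohexyl]-2,2-dimethyl-4H-1,3-dioxin-4-one | CC1(C)OC(CC(=O)CC(=O)CCc2ccc(OCc3ccccc3)c(OC)c2)=CC(=O)O1 | intermediate
11 | 5-[2-(4-benzyloxy-3-methoxyphenyl)ethyl]-5-hydroxy-2,2-dimethyl-5,6-dihydro-4H-1,3-benzodioxine-4,7(8H)-dione, racemic (in situ) | CC1(C)OC(=O)C2=C(CC(=O)CC2(O)CCc2ccc(OCc3ccccc3)c(OC)c2)O1 | intermediate
12 | 5-[2-(4-benzyloxy-3-methoxyphenyl)ethyl]-7-hydroxy-2,2-dimethyl-4H-1,3-benzodioxin-4-one | CC1(C)OC(=O)c2c(CCc3ccc(OCc4ccccc4)c(OC)c3)cc(O)cc2O1 | intermediate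
13 | 7-benzyloxy-5-[2-(4-benzyloxy-3-methoxyphenyl)ethyl]-2,2-dimethyl-4H-1,3-benzodioxin-4-one | CC1(C)OC(=O)c2c(CCc3ccc(OCc4ccccc4)c(OC)c3)cc(OCc3ccccc3)cc2O1 | intermediate
14 | methyl 4-benzyloxy-6-[2-(4-benzyloxy-3-methoxyphenyl)ethyl]-2-hydroxybenzoate (in situ as its sodium phenoxide) | COC(=O)c1c(O)cc(OCc2ccccc2)cc1CCc1ccc(OCc2ccccc2)c(OC)c1 | intermediate
15 | methyl 4-benzyloxy-2-[2-(4-benzyloxy-3-methoxyphenyl)ethyl]-6-methoxybenzoate | COC(=O)c1c(OC)cc(OCc2ccccc2)cc1CCc1ccc(OCc2ccccc2)c(OC)c1 | intermediate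
16 | {4-benzyloxy-2-[2-(4-benzyloxy-3-methoxyphenyl)ethyl]-6-methoxyphenyl}methanol | OCc1c(OC)cc(OCc2ccccc2)cc1CCc1ccc(OCc2ccccc2)c(OC)c1 | intermediate
17 | 4-benzyloxy-2-[2-(4-benzyloxy-3-methoxyphenyl)ethyl]-6-methoxybenzaldehyde | O=Cc1c(OC)cc(OCc2ccccc2)cc1CCc1ccc(OCc2ccccc2)c(OC)c1 | intermediate
18 | 4-benzyloxy-2-[2-(4-benzyloxy-3-methoxyphenyl)ethyl]-6-methoxybenzoic acid | OC(=O)c1c(OC)cc(OCc2ccccc2)cc1CCc1ccc(OCc2ccccc2)c(OC)c1 | intermediate
19 | 5-benzyloxy-1-[2-(4-benzyloxy-3-methoxyphenyl)ethyl]-2-iodo-3-methoxybenzene | Ic1c(OC)cc(OCc2ccccc2)cc1CCc1ccc(OCc2ccccc2)c(OC)c1 | intermediate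
20 | {4-benzyloxy-2-[2-(4-benzyloxy-3-methoxyphenyl)ethyl]-6-methoxyphenyl}lithium (in situ) | [Li]c1c(OC)cc(OCc2ccccc2)cc1CCc1ccc(OCc2ccccc2)c(OC)c1 | intermediate
21 | bis{4-benzyloxy-2-[2-(4-benzyloxy-3-methoxyphenyl)ethyl]-6-methoxyphenyl}methanol | OC(c1c(OC)cc(OCc2ccccc2)cc1CCc1ccc(OCc2ccccc2)c(OC)c1)c1c(OC)cc(OCc2ccccc2)cc1CCc1ccc(OCc2ccccc2)c(OC)c1 | intermediate
22 | bis{4-hydroxy-2-[2-(4-hydroxy-3-methoxyphenyl)ethyl]-6-methoxyphenyl}methane (CNP0079383.0) | COc1cc(CCc2cc(O)cc(OC)c2Cc2c(CCc3ccc(O)c(OC)c3)cc(O)cc2OC)ccc1O | target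

Total step count: 13.
Longest linear sequence: 10 steps (1, 2, 4, 5, 6, 7, 8, 9, 12, 13; the branch through steps 10 and 11 is equally long).

Steps most likely to fail

Step 11. Ipso-substitution may lose out to electrophilic iodination at the activated C4 and C6 positions of ring A, or to plain protodecarboxylation. Fallback: setting out from acid 18, a Curtius rearrangement (diphenylphosphoryl azide, Et3N, toluene, rt then 90 °C) should pass through 4-benzyloxy-2-[2-(4-benzyloxy-3-methoxyphenyl)ethyl]-6-methoxybenzoyl azide F1 to the isocyanate 5-benzyloxy-1-[2-(4-benzyloxy-3-methoxyphenyl)ethyl]-2-isocyanato-3-methoxybenzene F2. Aqueous KOH in THF should hydrolyse F2 to 4-benzyloxy-2-[2-(4-benzyloxy-3-methoxyphenyl)ethyl]-6-methoxyaniline F3. Diazotization in the presence of iodide (NaNO2, 4-methylbenzenesulfonic acid, KI, MeCN–H2O, rt) should then lead, through the diazonium 4-methylbenzenesulfonate F4, by a Sandmeyer-type substitution to iodide 19, where the route is rejoined.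

Step 5. The aldol adduct may stall before dehydration, or the dioxinone may fragment to an acylketene that is lost to pyrone formation or oligomerization. Fallback: setting out from 10, the mask is removed first. Heating in toluene with methanol (110 °C, sealed) should trap the acylketene as methyl 9-(4-benzyloxy-3-methoxyphenyl)-3,5,7-trioxononanoate F5. Cs2CO3 in MeOH, then HCl in MeOH, should effect the same C2-to-C7 aldol aromatization to methyl 6-[2-(4-benzyloxy-3-methoxyphenyl)ethyl]-2,4-dihydroxybenzoate F6. Because the 2-hydroxyl is hydrogen-bonded to the ester, BnBr (1 equiv) and K2CO3 in acetone should benzylate only the 4-hydroxyl and give 14, which enters the methylation stage of step 7.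

Step 4. The dianion may enolize the amide in place of adding to it, and the product may cyclize or decompose during work-up. Fallback: setting out from acid 2 and dienolate 7 (made from 5 as in step 3), the chain is assembled by acylation of a β-keto ester and decarboxylation. Oxalyl chloride with catalytic DMF in CH2Cl2 should convert 2 into 3-(4-benzyloxy-3-methoxyphenyl)propanoyl chloride F7. Dienolate 7 and allyl malonyl chloride (THF, −78 °C) should give allyl 4-(2,2-dimethyl-4-oxo-4H-1,3-dioxin-6-yl)-3-oxobutanoate F8. C-Acylation of F8 with F7 (MgCl2, pyridine, CH2Cl2, 0 °C) should give allyl 2-[3-(4-benzyloxy-3-methoxyphenyl)propanoyl]-4-(2,2-dimethyl-4-oxo-4H-1,3-dioxin-6-yl)-3-oxobutanoate F9. Deallylation and decarboxylation with Pd(PPh3)4 (zerovalent palladium) and morpholine in THF at 0 °C should then return diketo-dioxinone 10.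

Further compounds
F1 | step 11 | 4-benzyloxy-2-[2-(4-benzyloxy-3-methoxyphenyl)ethyl]-6-methoxybenzoyl azide | [N-]=[N+]=NC(=O)c1c(OC)cc(OCc2ccccc2)cc1CCc1ccc(OCc2ccccc2)c(OC)c1
F2 | step 11 | 5-benzyloxy-1-[2-(4-benzyloxy-3-methoxyphenyl)ethyl]-2-isocyanato-3-methoxybenzene | O=C=Nc1c(OC)cc(OCc2ccccc2)cc1CCc1ccc(OCc2ccccc2)c(OC)c1
F3 | step 11 | 4-benzyloxy-2-[2-(4-benzyloxy-3-methoxyphenyl)ethyl]-6-methoxyaniline | Nc1c(OC)cc(OCc2ccccc2)cc1CCc1ccc(OCc2ccccc2)c(OC)c1
F4 | step 11 | 4-benzyloxy-2-[2-(4-benzyloxy-3-methoxyphenyl)ethyl]-6-methoxybenzenediazonium 4-methylbenzenesulfonate | N#[N+]c1c(OC)cc(OCc2ccccc2)cc1CCc1ccc(OCc2ccccc2)c(OC)c1.Cc1ccc(S(=O)(=O)[O-])cc1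
F5 | step 5 | methyl 9-(4-benzyloxy-3-methoxyphenyl)-3,5,7-trioxononanoate | COC(=O)CC(=O)CC(=O)CC(=O)CCc1ccc(OCc2ccccc2)c(OC)c1
F6 | step 5 | methyl 6-[2-(4-benzyloxy-3-methoxyphenyl)ethyl]-2,4-dihydroxybenzoate | COC(=O)c1c(O)cc(O)cc1CCc1ccc(OCc2ccccc2)c(OC)c1
F7 | step 4 | 3-(4-benzyloxy-3-methoxyphenyl)propanoyl chloride | COc1cc(CCC(=O)Cl)ccc1OCc1ccccc1
F8 | step 4 | allyl 4-(2,2-dimethyl-4-oxo-4H-1,3-dioxin-6-yl)-3-oxobutanoate | C=CCOC(=O)CC(=O)CC1=CC(=O)OC(C)(C)O1
F9 | step 4 | allyl 2-[3-(4-benzyloxy-3-methoxyphenyl)propanoyl]-4-(2,2-dimethyl-4-oxo-4H-1,3-dioxin-6-yl)-3-oxobutanoate | C=CCOC(=O)C(C(=O)CCc1ccc(OCc2ccccc2)c(OC)c1)C(=O)CC1=CC(=O)OC(C)(C)O1
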